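**Plan**

1. Retrosynthesis (labdane numbering): the 15,16-lactone is cut at O–C15 (Baeyer–Villiger of a spiro-cyclobutanone), then at C13–C14 and C15–C16 (ketene [2+2]), O–C13 (alkynol cyclization), C11–C12 (epoxide opening), C8–CH3 and C9=C11. The 19,6-lactone is cut at O–C19, and ring A at C2–C3 and C4–C5.
2. Enabling feature: C3–C4 with its methyl (C18) and carboxyl (C19) is a methacrylate unit. It lies between C2, the second carbon of an arm on quaternary C10, and C5, the α-carbon of oxygenated C6 in ring B. A C2 radical (decarboxylation of a propanoic acid arm) and a C5=C6 silyl enol ether of a C6 ketone therefore let one radical annulation insert methyl methacrylate and close ring A.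
3. Forward order: ring B (cyclohexane-1,4-dione monoketal) → quaternary C10 with propanoate arm → ene-dione → ring A by annulation → 19,6-lactone → C9 methylene and C8 ketone → 9α,11-epoxide and C8 methyl carbinol → spiro-tetrahydrofuran → spiro-cyclobutanone → spiro-lactone.
4. Stereochemistry: C10 from an auxiliary-controlled Michael addition; C4 from the annulation transition state; C5 by kinetic protonation; C6, C9 and C8 by α-face attack on the trans-decalin (hydride, epoxide oxygen, methyl); C13 by a catalyst-controlled Baeyer–Villiger desymmetrization.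

Key step: step 6

Remark: positions are numbered as in labdanes (C1–C10 decalin, C11–C16 side chain, C17 on C8, C18/C19 on C4, C20 on C10); α and β are the faces of the usual labdane drawing (C20 is β).
Assumption: racemic ketone 1 is taken as a purchasable building block; both of its enantiomers converge in step 1.

Step 1
Reactants: 1 7-methyl-1,4-dioxaspiro[4.5]decan-8-one; 2 (S)-1-phenylethylamine; 3 tert-butyl acrylate
Product: 6 tert-butyl 3-[(7S)-7-methyl-8-oxo-1,4-dioxaspiro[4.5]decan-7-yl]propanoate, via imine 4 (not isolated), via alkylated imine 5 (not isolated)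
Conditions: 2, TsOH (cat.), toluene, reflux, –H2O; then 3, 50 °C; then 20% aq. AcOH, THF, 20 °C
Reagents that add atoms: water, O
Why: Imine 4 should react through its more substituted secondary enamine tautomer in an asymmetric Michael addition (deracemizing alkylation of a chiral imine), the acrylate approaching the enamine face anti to the phenyl group in a compact aza-ene-like transition state, so that both enantiomers of 1 converge on the (S)-configured quaternary C10 before mild hydrolysis returns the ketone.

Step 2
Reactants: 6 tert-butyl 3-[(7S)-7-methyl-8-oxo-1,4-dioxaspiro[4.5]decan-7-yl]propanoate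
Product: 7 3-[(1S)-1-methyl-2,5-dioxocyclohexyl]propanoic acid
Conditions: TFA/H2O (9:1), CH2Cl2, 0 → 20 °C
Reagents that add atoms: water, O
Why: Aqueous trifluoroacetic acid should hydrolyze the dioxolane and cleave the tert-butyl ester in one operation (acetal hydrolysis and ester acidolysis) without touching the quaternary center.

Step 3
Reactants: 7 3-[(1S)-1-methyl-2,5-dioxocyclohexyl]propanoic acid
Product: 8 3-[(1S)-1-methyl-2,5-dioxocyclohex-3-en-1-yl]propanoic acid
Conditions: IBX (2.2 equiv), DMSO, 70 °C
Reagents that add atoms: none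
Why: IBX dehydrogenation of the 1,4-diketone can only place the double bond at C7=C8 because C10 carries no hydrogen, which gives an ene-dione whose only enolizable carbon is C5.

Step 4
Reactants: 8 3-[(1S)-1-methyl-2,5-dioxocyclohex-3-en-1-yl]propanoic acid; 9 N-hydroxyphthalimide
Product: 10 1,3-dioxoisoindolin-2-yl 3-[(1S)-1-methyl-2,5-dioxocyclohex-3-en-1-yl]propanoate
Conditions: iPrN=C=NiPr, DMAP (cat.), CH2Cl2, 0 → 20 °C
Reagents that add atoms: none
Why: Carbodiimide esterification should turn the acid into a redox-active N-acyloxyphthalimide without affecting the ene-dione.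

Step 5
Reactants: 10 1,3-dioxoisoindolin-2-yl 3-[(1S)-1-methyl-2,5-dioxocyclohex-3-en-1-yl]propanoate
Product: 11 1,3-dioxoisoindolin-2-yl 3-[(1S)-3-(tert-butyldimethylsilyloxy)-1-methyl-6-oxocyclohexa-2,4-dien-1-yl]propanoate
Conditions: TBSOTf (1.05 equiv), Et3N, CH2Cl2, –78 °C
Reagents that add atoms: tert-butyldimethylsilyl triflate, CC(C)(C)[Si](C)(C)OS(=O)(=O)C(F)(F)F
Why: Soft enolization (silyl triflate and tertiary amine) can only remove a proton from C5, so O-silylation of the C6 carbonyl should give the regiodefined C5=C6 silyl dienol ether.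

Step 6
Reactants: 11 1,3-dioxoisoindolin-2-yl 3-[(1S)-3-(tert-butyldimethylsilyloxy)-1-methyl-6-oxocyclohexa-2,4-dien-1-yl]propanoate; 12 methyl methacrylate
Product: 13 methyl 6,9-dioxo-11,12,13,14,15,16,17-heptanor-5β-labd-7-en-19-oate (cis-fused ene-dione ester)
Conditions: fac-Ir(ppy)3 (1 mol %), 12 (10 equiv, about 1 M), MeCN, 450 nm LEDs, 25 °C; aqueous work-up
Reagents that add atoms: none
Why: Proposed new method: the excited trivalent iridium catalyst should reduce the N-acyloxyphthalimide of 11; loss of CO2 and phthalimide anion gives the primary C2 radical, which adds to the CH2 terminus (C3) of 12, and the resulting tertiary C4 ester radical closes ring A on C5 of the silyl dienol ether before the captodative C6/C8 radical is oxidized by tetravalent iridium and desilylated to the ene-dione, the closest known reactions being the photoredox decarboxylative Giese addition of such esters and the radical alkylation of silyl enol ethers with radical–polar crossover. Ring A is closed in the 6-exo-trig mode. C4 is set in the cyclization transition state, where the planar ester group should point away from ring B and its silyloxy group while the smaller methyl group lies under C6, which places C19 on the same face of ring A as the C10 methyl group. C5 is formed cis to the tether (5β-H) because the chain can only reach the face of ring B from which it hangs, and this center is corrected in step 7. The chemoselectivity needed is polarity-gated: the nucleophilic primary radical should prefer the electron-poor acrylate (in excess) over the electron-rich dienol ether, and the electrophilic C4 radical should prefer the electron-rich C5 terminus over a second acrylate; the silyl dienol ether, regiodefined because C5 is the only enolizable position of the ene-dione, secures both.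

Step 7
Reactants: 13 methyl 6,9-dioxo-11,12,13,14,15,16,17-heptanor-5β-labd-7-en-19-oate
Product: 15 methyl 6,9-dioxo-11,12,13,14,15,16,17-heptanorlabd-7-en-19-oate (trans-fused), via potassium dienolate 14 (not isolated)
Conditions: KOtBu (1.05 equiv), THF, –20 °C; then AcOH (5 equiv), –78 °C
Reagents that add atoms: none
Why: Deprotonation at C5 gives the planar dienolate, and kinetic protonation should occur from the α-face because the β-face of C5 is flanked by the axial C10 methyl and C4 ester groups, which sets 5α-H and the trans ring fusion.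

Step 8
Reactants: 15 methyl 6,9-dioxo-11,12,13,14,15,16,17-heptanorlabd-7-en-19-oate
Product: 16 methyl 6,9-dioxo-11,12,13,14,15,16,17-heptanorlabdan-19-oate
Conditions: H2 (1 atm), Pd/C, EtOAc, 20 °C
Reagents that add atoms: none
Why: Heterogeneous catalytic hydrogenation should saturate the electron-poor C7=C8 bond of the ene-dione and creates no stereocenter.

Step 9
Reactants: 16 methyl 6,9-dioxo-11,12,13,14,15,16,17-heptanorlabdan-19-oate
Product: 18 9β-hydroxy-11,12,13,14,15,16,17-heptanorlabdan-19,6β-olide, via diol ester 17 (not isolated)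
Conditions: NaBH4 (2 equiv), MeOH/THF, 0 → 20 °C; aq. NH4Cl
Reagents that add atoms: none
Why: Borohydride reduction should deliver hydride to C6 from the α-face, away from the syn-axial C10 methyl and C4 ester groups, and the 6β-alkoxide then closes the γ-lactone on the 1,3-diaxial C19 methyl ester (reduction–lactonization), while the C9 ketone is reduced to a carbinol that is reoxidized in step 10.

Step 10
Reactants: 18 9β-hydroxy-11,12,13,14,15,16,17-heptanorlabdan-19,6β-olide
Product: 19 9-oxo-11,12,13,14,15,16,17-heptanorlabdan-19,6β-olide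
Conditions: Dess–Martin periodinane, NaHCO3, CH2Cl2, 20 °C
Reagents that add atoms: none
Why: Dess–Martin oxidation should return the C9 ketone while the lactone stays inert.

Step 11
Reactants: 19 9-oxo-11,12,13,14,15,16,17-heptanorlabdan-19,6β-olide
Product: 20 12,13,14,15,16,17-hexanorlabd-9(11)-en-19,6β-olide
Conditions: Ph3PCH3Br, KOtBu, toluene, 90 °C
Reagents that add atoms: methyltriphenylphosphonium bromide, C[P+](c1ccccc1)(c1ccccc1)c1ccccc1.[Br-]
Why: Wittig methylenation should install C11 as an exocyclic methylene group on the hindered C9 ketone, heat compensating for the neighboring quaternary C10.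

Step 12
Reactants: 20 12,13,14,15,16,17-hexanorlabd-9(11)-en-19,6β-olide
Product: 22 8-oxo-12,13,14,15,16,17-hexanorlabd-9(11)-en-19,6β-olide, via allylic alcohol 21 (not isolated)
Conditions: SeO2 (0.5 equiv), t-BuOOH (3 equiv), CH2Cl2, 20 °C; then Dess–Martin periodinane, NaHCO3
Reagents that add atoms: tert-butyl hydroperoxide, CC(C)(C)OO
Why: Riley allylic oxidation (ene reaction then [2,3]-sigmatropic shift) can only functionalize C8, the sole allylic CH2 of the 1,1-disubstituted alkene, and oxidation of the allylic alcohol gives the exo-methylene ketone, which erases the C8 stereocenter.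

Step 13
Reactants: 22 8-oxo-12,13,14,15,16,17-hexanorlabd-9(11)-en-19,6β-olide
Product: 23 9α,11-epoxy-8-oxo-12,13,14,15,16,17-hexanorlabdan-19,6β-olide
Conditions: t-BuOOH (1.5 equiv), DBU (0.2 equiv), CH2Cl2, –20 °C
Reagents that add atoms: tert-butyl hydroperoxide, CC(C)(C)OO
Why: In this Weitz–Scheffer epoxidation the peroxide anion adds to C11 and the C8 enolate closes on oxygen, which should place the epoxide oxygen on the α-face of C9, anti to the axial C10 methyl group, a catalytic base at low temperature being chosen to spare the β-acyloxy ketone.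

Step 14
Reactants: 23 9α,11-epoxy-8-oxo-12,13,14,15,16,17-hexanorlabdan-19,6β-olide
Product: 25 9α,11-epoxy-8β-(trimethylsilyloxy)-12,13,14,15,16-pentanorlabdan-19,6β-olide, via cerium alkoxide 24 (not isolated)
Conditions: MeLi, CeCl3, THF, –78 °C; then Me3SiCl, –78 → 20 °C
Reagents that add atoms: methyllithium, [Li]C; chlorotrimethylsilane, C[Si](C)(C)Cl
Why: The weakly basic organocerium reagent should add 1,2 to the C8 ketone from the α-face (equatorial attack), because the β-face is blocked by the syn-axial C10 methyl group and the 6β lactone oxygen, giving 8α-methyl and 8β-oxygen, and the alkoxide is capped in the same flask as its trimethylsilyl ether.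

Step 15
Reactants: 25 9α,11-epoxy-8β-(trimethylsilyloxy)-12,13,14,15,16-pentanorlabdan-19,6β-olide
Product: 26 9α-hydroxy-8β-(trimethylsilyloxy)-14,15-dinorlabd-13(16)-yn-19,6β-olide
Conditions: propargylmagnesium bromide (3 equiv), Et2O/THF, –20 → 0 °C; aq. NH4Cl
Reagents that add atoms: propargylmagnesium bromide, C#CC[Mg]Br
Why: Grignard opening of the spiro-epoxide at its unsubstituted carbon C11 (SN2) should leave the C9–O bond and its α-configuration intact and supplies C12, C13 and C16.

Step 16
Reactants: 26 9α-hydroxy-8β-(trimethylsilyloxy)-14,15-dinorlabd-13(16)-yn-19,6β-olide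
Product: 27 9α,13-epoxy-8β-(trimethylsilyloxy)-14,15-dinorlabd-13(16)-en-19,6β-olide
Conditions: Ph3PAuNTf2 (2 mol %), CH2Cl2, 20 °C; Et3N quench
Reagents that add atoms: none
Why: Gold-catalyzed 5-exo-dig hydroalkoxylation of the alkyne by the only free hydroxyl (9α-OH) should form the spiro-tetrahydrofuran as its 2-methylene enol ether.

Step 17
Reactants: 27 9α,13-epoxy-8β-(trimethylsilyloxy)-14,15-dinorlabd-13(16)-en-19,6β-olide
Product: 28 spiro-2,2-dichlorocyclobutanone at C13 (C14 = CCl2, C15 = CO, C16 = CH2) of 9α,13-epoxy-8β-(trimethylsilyloxy)labdan-19,6β-olide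
Conditions: Cl2CHCOCl (2 equiv), Et3N (slow addition), hexane/Et2O, 0 → 20 °C
Reagents that add atoms: dichloroacetyl chloride, ClC(Cl)C(Cl)=O
Why: The [2+2] cycloaddition of dichloroketene with the electron-rich exocyclic enol ether should be regioselective (carbonyl carbon to the CH2 terminus C16, CCl2 to the oxygen-bearing C13), and the C13 configuration of this adduct is immaterial because it is lost in step 18.

Step 18
Reactants: 28 spiro-2,2-dichlorocyclobutanone at C13 of 9α,13-epoxy-8β-(trimethylsilyloxy)labdan-19,6β-olide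
Product: 30 spiro-cyclobutanone at C13 of 9α,13-epoxy-8β-hydroxylabdan-19,6β-olide, via silyl ether 29 (not isolated)
Conditions: Zn dust, AcOH, 20 °C; then 1 M HCl, THF, 0 °C
Reagents that add atoms: none
Why: Zinc should remove both chlorines (reductive dehalogenation of an α,α-dichloroketone) to give a cyclobutanone whose two CH2 groups flank a non-stereogenic C13, and dilute acid then cleaves the tertiary trimethylsilyl ether.

Step 19
Reactants: 30 spiro-cyclobutanone at C13 of 9α,13-epoxy-8β-hydroxylabdan-19,6β-olide
Product: 31 (13S)-9α,13-epoxy-8β-hydroxylabdane-19,6β:15,16-diolide (target)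
Conditions: 30% aq. H2O2 (1.5 equiv), chiral BINOL-derived phosphoric acid (10 mol %), CHCl3, –40 °C
Reagents that add atoms: hydrogen peroxide, OO
Why: Catalytic asymmetric Baeyer–Villiger oxidation desymmetrizes the 3,3-disubstituted cyclobutanone, the chiral acid selecting which of the two diastereotopic CH2 groups migrates in the Criegee intermediate so that oxygen is inserted between C15 and C16 and C13 is set, the catalyst antipode giving this sense being chosen in a trial with both.

**Compound list**

1 | 7-methyl-1,4-dioxaspiro[4.5]decan-8-one (racemic) | CC1CC2(CCC1=O)OCCO2 | starting material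
2 | (S)-1-phenylethylamine | C[C@H](N)c1ccccc1 | starting material
3 | tert-butyl acrylate | C=CC(=O)OC(C)(C)C | starting material
4 | N-[(1S)-1-phenylethyl]imine of 1 (C7 not defined, it equilibrates through the enamine) | CC1CC2(CCC1=N[C@@H](C)c1ccccc1)OCCO2 | intermediate (not isolated)
5 | tert-butyl 3-[(7S)-7-methyl-8-{[(1S)-1-phenylethyl]imino}-1,4-dioxaspiro[4.5]decan-7-yl]propanoate | CC(C)(C)OC(=O)CC[C@@]1(C)CC2(CCC1=N[C@@H](C)c1ccccc1)OCCO2 | intermediate (not isolated)
6 | tert-butyl 3-[(7S)-7-methyl-8-oxo-1,4-dioxaspiro[4.5]decan-7-yl]propanoate | CC(C)(C)OC(=O)CC[C@@]1(C)CC2(CCC1=O)OCCO2 | intermediate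
7 | 3-[(1S)-1-methyl-2,5-dioxocyclohexyl]propanoic acid | OC(=O)CC[C@@]1(C)CC(=O)CCC1=O | intermediate
8 | 3-[(1S)-1-methyl-2,5-dioxocyclohex-3-en-1-yl]propanoic acid | OC(=O)CC[C@@]1(C)CC(=O)C=CC1=O | intermediate
9 | N-hydroxyphthalimide | ON1C(=O)c2ccccc2C1=O | starting material
10 | 1,3-dioxoisoindolin-2-yl 3-[(1S)-1-methyl-2,5-dioxocyclohex-3-en-1-yl]propanoate | O=C(CC[C@@]1(C)CC(=O)C=CC1=O)ON1C(=O)c2ccccc2C1=O | intermediate
11 | 1,3-dioxoisoindolin-2-yl 3-[(1S)-3-(tert-butyldimethylsilyloxy)-1-methyl-6-oxocyclohexa-2,4-dien-1-yl]propanoate | O=C(CC[C@@]1(C)C=C(O[Si](C)(C)C(C)(C)C)C=CC1=O)ON1C(=O)c2ccccc2C1=O | intermediate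
12 | methyl methacrylate | C=C(C)C(=O)OC | starting material
13 | methyl 6,9-dioxo-11,12,13,14,15,16,17-heptanor-5β-labd-7-en-19-oate (A/B cis, 5β-H; 4α-methyl, 4β-CO2Me, 10β-methyl) | COC(=O)[C@@]1(C)CCC[C@@](C)([C@@H]1C(=O)C=C2)C2=O | intermediate
14 | potassium C5=C6 dienolate of 13 | COC(=O)[C@@]1(C)CCC[C@@](C)(C1=C([O-])C=C2)C2=O.[K+] | intermediate (not isolated)
15 | methyl 6,9-dioxo-11,12,13,14,15,16,17-heptanorlabd-7-en-19-oate (A/B trans, 5α-H) | COC(=O)[C@@]1(C)CCC[C@@](C)([C@H]1C(=O)C=C2)C2=O | intermediate
16 | methyl 6,9-dioxo-11,12,13,14,15,16,17-heptanorlabdan-19-oate (5α-H) | COC(=O)[C@@]1(C)CCC[C@@](C)([C@H]1C(=O)CC2)C2=O | intermediate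
17 | methyl 6β,9β-dihydroxy-11,12,13,14,15,16,17-heptanorlabdan-19-oate | COC(=O)[C@@]1(C)CCC[C@@](C)([C@H]1[C@H](O)CC2)[C@H]2O | intermediate (not isolated)
18 | 9β-hydroxy-11,12,13,14,15,16,17-heptanorlabdan-19,6β-olide | C1C[C@H]2OC(=O)[C@@]3(C)CCC[C@@](C)([C@@H]23)[C@H]1O | intermediate
19 | 9-oxo-11,12,13,14,15,16,17-heptanorlabdan-19,6β-olide | C1C[C@H]2OC(=O)[C@@]3(C)CCC[C@@](C)([C@@H]23)C1=O | intermediate
20 | 12,13,14,15,16,17-hexanorlabd-9(11)-en-19,6β-olide (C9=C11H2) | C1C[C@H]2OC(=O)[C@@]3(C)CCC[C@@](C)([C@@H]23)C1=C | intermediate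
21 | 8-hydroxy-12,13,14,15,16,17-hexanorlabd-9(11)-en-19,6β-olide (C8 epimers) | OC1C[C@H]2OC(=O)[C@@]3(C)CCC[C@@](C)([C@@H]23)C1=C | intermediate (not isolated)
22 | 8-oxo-12,13,14,15,16,17-hexanorlabd-9(11)-en-19,6β-olide | O=C1C[C@H]2OC(=O)[C@@]3(C)CCC[C@@](C)([C@@H]23)C1=C | intermediate
23 | 9α,11-epoxy-8-oxo-12,13,14,15,16,17-hexanorlabdan-19,6β-olide | O=C1C[C@H]2OC(=O)[C@@]3(C)CCC[C@@](C)([C@@H]23)[C@@]14CO4 | intermediate
24 | dichlorocerium 8β-alkoxide of 9α,11-epoxy-8β-hydroxy-12,13,14,15,16-pentanorlabdan-19,6β-olide (8α-methyl) | C[C@]1(O[Ce](Cl)Cl)C[C@H]2OC(=O)[C@@]3(C)CCC[C@@](C)([C@@H]23)[C@@]14CO4 | intermediate (not isolated)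
25 | 9α,11-epoxy-8β-(trimethylsilyloxy)-12,13,14,15,16-pentanorlabdan-19,6β-olide | C[C@]1(O[Si](C)(C)C)C[C@H]2OC(=O)[C@@]3(C)CCC[C@@](C)([C@@H]23)[C@@]14CO4 | intermediate
26 | 9α-hydroxy-8β-(trimethylsilyloxy)-14,15-dinorlabd-13(16)-yn-19,6β-olide | C[C@]1(O[Si](C)(C)C)C[C@H]2OC(=O)[C@@]3(C)CCC[C@@](C)([C@@H]23)[C@@]1(O)CCC#C | intermediate
27 | 9α,13-epoxy-8β-(trimethylsilyloxy)-14,15-dinorlabd-13(16)-en-19,6β-olide | C[C@]1(O[Si](C)(C)C)C[C@H]2OC(=O)[C@@]3(C)CCC[C@@](C)([C@@H]23)[C@@]12CCC(=C)O2 | intermediate
28 | spiro-2,2-dichlorocyclobutanone at C13 of 9α,13-epoxy-8β-(trimethylsilyloxy)labdan-19,6β-olide (C13 epimers) | C[C@]1(O[Si](C)(C)C)C[C@H]2OC(=O)[C@@]3(C)CCC[C@@](C)([C@@H]23)[C@@]12CCC1(CC(=O)C1(Cl)Cl)O2 | intermediate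
29 | spiro-cyclobutanone at C13 of 9α,13-epoxy-8β-(trimethylsilyloxy)labdan-19,6β-olide | C[C@]1(O[Si](C)(C)C)C[C@H]2OC(=O)[C@@]3(C)CCC[C@@](C)([C@@H]23)[C@@]12CCC1(CC(=O)C1)O2 | intermediate (not isolated)
30 | spiro-cyclobutanone at C13 of 9α,13-epoxy-8β-hydroxylabdan-19,6β-olide | C[C@]1(O)C[C@H]2OC(=O)[C@@]3(C)CCC[C@@](C)([C@@H]23)[C@@]12CCC1(CC(=O)C1)O2 | intermediate
31 | (13S)-9α,13-epoxy-8β-hydroxylabdane-19,6β:15,16-diolide (carbonyls at C19 and C15) | C[C@]1(O)C[C@H]2OC(=O)[C@@]3(C)CCC[C@@](C)([C@@H]23)[C@@]12CC[C@]1(COC(=O)C1)O2 | target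

**Step count and risks**

Total: 19 steps. Longest linear sequence: 19 steps (1 to 31).

Steps most likely to fail:

1. Step 6 (the annulation). The cascade may leak at three points: closure of the primary radical onto ring B before it meets the acrylate, oligomerization of the C4 radical before it cyclizes, or inefficient oxidation of the final radical, which would stall the catalytic cycle. Fallback (known chemistry, the two bonds made one after the other), from 7 back to 13: acid 7 is converted with 9 and the carbodiimide into the N-acyloxyphthalimide of the saturated dione F1. Having no alkene, it should undergo the standard reductive photoredox Giese addition to 12 (Ru(bpy)3(PF6)2, Hantzsch ester, iPr2NEt, blue LEDs) to give the diketo ester F2. IBX dehydrogenation gives the ene-dione ester F3. The C4–C5 bond is then closed by intramolecular oxidative coupling of the ketone and ester enolates (LDA, 2.2 equiv, then Fe(acac)3), which returns to the route at 13, the C4 epimers being separated there.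

2. Step 7 (C5 protonation). Removal of the hindered C5 hydrogen may be slow, or the enolate may re-equilibrate during the quench, leaving cis-fused material. Fallback, from 13 back to 19: 13 is converted with TBSOTf and Et3N into the C5=C6 silyl dienol ether F4. Hydrogenation from the open α-face (H2, [Ir(cod)(PCy3)(py)]PF6, or Pd/C under pressure) saturates C7=C8 and C5=C6 and should give the 6β-silyloxy ketone F5 with 5α-H. Fluoride (Bu4NF) then frees the 6β-alkoxide, which lactonizes onto C19 and rejoins the route at 19; steps 8 to 10 are skipped.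

3. Step 19 (Baeyer–Villiger desymmetrization). The catalyst may discriminate poorly between the two nearly equivalent CH2 groups, giving C13 epimers. Fallback, from 28 to 31: the C13 epimers of 28 are separated, and the one with CCl2 on the C8 side of the tetrahydrofuran is oxidized with mCPBA and NaHCO3. Because a CCl2 group does not migrate, oxygen should be inserted only next to C16, giving the dichlorolactone F6. Zn in AcOH followed by dilute HCl then leads to 31.

**Further compounds**

F1 | step 6 | 1,3-dioxoisoindolin-2-yl 3-[(1S)-1-methyl-2,5-dioxocyclohexyl]propanoate | O=C(CC[C@@]1(C)CC(=O)CCC1=O)ON1C(=O)c2ccccc2C1=O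
F2 | step 6 | methyl 2-methyl-5-[(1S)-1-methyl-2,5-dioxocyclohexyl]pentanoate (C2 epimers) | COC(=O)C(C)CCC[C@@]1(C)CC(=O)CCC1=O
F3 | step 6 | methyl 2-methyl-5-[(1S)-1-methyl-2,5-dioxocyclohex-3-en-1-yl]pentanoate (C2 epimers) | COC(=O)C(C)CCC[C@@]1(C)CC(=O)C=CC1=O
F4 | step 7 | methyl 6-(tert-butyldimethylsilyloxy)-9-oxo-11,12,13,14,15,16,17-heptanorlabda-5,7-dien-19-oate | COC(=O)[C@@]1(C)CCC[C@@](C)(C1=C(O[Si](C)(C)C(C)(C)C)C=C2)C2=O
F5 | step 7 | methyl 6β-(tert-butyldimethylsilyloxy)-9-oxo-11,12,13,14,15,16,17-heptanorlabdan-19-oate (5α-H) | COC(=O)[C@@]1(C)CCC[C@@](C)([C@H]1[C@H](O[Si](C)(C)C(C)(C)C)CC2)C2=O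
F6 | step 19 | 14,14-dichloro-9α,13-epoxy-8β-(trimethylsilyloxy)labdane-19,6β:15,16-diolide (C13 as in 31) | C[C@]1(O[Si](C)(C)C)C[C@H]2OC(=O)[C@@]3(C)CCC[C@@](C)([C@@H]23)[C@@]12CC[C@]1(COC(=O)C1(Cl)Cl)O2
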